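The γ-butyrolactone (ring atoms O1, C2, C3, C4, C5) is opened at the acyl bond O1–C2. Its β-carbon C4 carries two CH2 groups, ring C5H2 and the veratryl CH2, so C4 is traced back to a prochiral CH(CH2OH)2 unit next to the α-carbon C3. In one operation, weak acid frees this diol, closes the lactone and lets the two possible lactones equilibrate to the one whose spare CH2OH is trans to the C3 side chain, so C3 sets C4. The precursor is an Evans syn-aldol acid bearing a 2,2-dimethyl-1,3-dioxan-5-yl group on its α-carbon, a benzylic TBS ether and a phenolic TIPS ether.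

Key step: step 8

Remark: the phenol is carried as a triisopropylsilyl ether, because an aryl tert-butyldimethylsilyl ether is easily lost in the basic peroxide of step 7; both silyl ethers still fall in one fluoride step.
Remark: the target is the trans lactone (3S,4R) with an (S) carbinol; the hydroxymethyl lactone of the key step has the same spatial arrangement but is named (3S,4S), because CH2OH outranks C3 whereas the benzylic CH2 does not.
Remark: benzyl (triphenylphosphoranylidene)acetate and (S)-4-benzyl-2-oxazolidinone are taken as commercial.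

Step 1
Reactants: 1 2,2-dimethyl-1,3-dioxan-5-one; 2 benzyl (triphenylphosphoranylidene)acetate
Product: 3 benzyl 2-(2,2-dimethyl-1,3-dioxan-5-ylidene)acetate
Conditions: CH2Cl2, rt
Reagents that add atoms: none
Why: Wittig olefination with a stabilised ylide under neutral conditions should give the exocyclic enoate without enolising the base-sensitive ketone, and the symmetric ring means no alkene geometry arises.

Step 2
Reactants: 3 benzyl 2-(2,2-dimethyl-1,3-dioxan-5-ylidene)acetate
Product: 4 2-(2,2-dimethyl-1,3-dioxan-5-yl)acetic acid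
Conditions: H2 (1 atm), 10% Pd/C, EtOAc, rt
Reagents that add atoms: none
Why: Heterogeneous catalytic hydrogenation should saturate the conjugated alkene and hydrogenolyse the benzyl ester in the same flask, giving the acid without aqueous acid near the ketal and without a stereocentre, since C5 of the dioxane carries two identical arms.

Step 3
Reactants: 4 2-(2,2-dimethyl-1,3-dioxan-5-yl)acetic acid; 5 (S)-4-benzyl-2-oxazolidinone
Product: 7 (S)-4-benzyl-3-[2-(2,2-dimethyl-1,3-dioxan-5-yl)acetyl]oxazolidin-2-one, via mixed pivalic anhydride 6 (not isolated)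
Conditions: PivCl, Et3N, THF, −20 °C; then 5, LiCl, −20 °C → rt
Reagents that add atoms: none
Why: Mixed-anhydride N-acylation of the oxazolidinone (LiCl/Et3N variant) should occur at the unhindered acyl carbon of the anhydride under weakly basic conditions that leave the ketal intact.

Step 4
Reactants: 8 vanillin
Product: 9 3-methoxy-4-(triisopropylsilyloxy)benzaldehyde
Conditions: TIPSCl, imidazole, DMF, rt
Reagents that add atoms: triisopropylsilyl chloride, CC(C)[Si](Cl)(C(C)C)C(C)C
Why: Standard silylation of a phenol with a silyl chloride and imidazole masks the acidic OH for the enolate, triflation and Grignard steps with a group that resists basic peroxide.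

Step 5
Reactants: 7 (S)-4-benzyl-3-[2-(2,2-dimethyl-1,3-dioxan-5-yl)acetyl]oxazolidin-2-one; 9 3-methoxy-4-(triisopropylsilyloxy)benzaldehyde
Product: 12 (S)-4-benzyl-3-[(2S,3S)-2-(2,2-dimethyl-1,3-dioxan-5-yl)-3-hydroxy-3-(3-methoxy-4-triisopropylsilyloxyphenyl)propanoyl]oxazolidin-2-one, via Z boron enolate 10 (not isolated), via boron aldolate 11 (not isolated)
Conditions: Bu2BOTf, i-Pr2NEt, CH2Cl2, 0 °C; then 9, −78 → 0 °C; pH 7 buffer, MeOH, 30% H2O2, 0 °C
Reagents that add atoms: none
Why: Evans syn-aldol reaction, in which the Z boron enolate adds to the aldehyde through a Zimmerman–Traxler chair on the enolate face away from the benzyl group of the (S)-auxiliary, so that C2 and C3 are set together as the (2S,3S) syn pair.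

Step 6
Reactants: 12 (S)-4-benzyl-3-[(2S,3S)-2-(2,2-dimethyl-1,3-dioxan-5-yl)-3-hydroxy-3-(3-methoxy-4-triisopropylsilyloxyphenyl)propanoyl]oxazolidin-2-one
Product: 13 (S)-4-benzyl-3-[(2S,3S)-3-(tert-butyldimethylsilyloxy)-2-(2,2-dimethyl-1,3-dioxan-5-yl)-3-(3-methoxy-4-triisopropylsilyloxyphenyl)propanoyl]oxazolidin-2-one
Conditions: TBSOTf, 2,6-lutidine, CH2Cl2, −78 → 0 °C
Reagents that add atoms: tert-butyldimethylsilyl triflate, CC(C)(C)[Si](C)(C)OS(=O)(=O)C(F)(F)F
Why: O-silylation with a silyl triflate and a hindered pyridine base should cap the hindered benzylic alcohol at low temperature without retro-aldol, so this oxygen can later neither lactonise nor displace the triflate.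

Step 7
Reactants: 13 (S)-4-benzyl-3-[(2S,3S)-3-(tert-butyldimethylsilyloxy)-2-(2,2-dimethyl-1,3-dioxan-5-yl)-3-(3-methoxy-4-triisopropylsilyloxyphenyl)propanoyl]oxazolidin-2-one
Product: 15 (2S,3S)-3-(tert-butyldimethylsilyloxy)-2-(2,2-dimethyl-1,3-dioxan-5-yl)-3-(3-methoxy-4-triisopropylsilyloxyphenyl)propanoic acid, via peroxy acid 14 (not isolated)
Conditions: LiOH, 30% H2O2, THF/H2O, 0 °C; Na2SO3 (aq); HCl (aq) to pH 4, 0 °C; used crude
Reagents that add atoms: hydrogen peroxide, OO
Why: Hydroperoxide cleavage of the N-acyl oxazolidinone (Evans LiOOH cleavage) should attack the exocyclic carbonyl to give the peroxy acid, which sulfite reduces to the acid, in a cold, weakly basic medium that should not epimerise C2 or remove the aryl TIPS ether, while stopping the acidification at pH 4 spares the ketal.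

Step 8
Reactants: 15 (2S,3S)-3-(tert-butyldimethylsilyloxy)-2-(2,2-dimethyl-1,3-dioxan-5-yl)-3-(3-methoxy-4-triisopropylsilyloxyphenyl)propanoic acid
Product: 18 (3S,4S)-3-[(S)-(tert-butyldimethylsilyloxy)(3-methoxy-4-triisopropylsilyloxyphenyl)methyl]-4-(hydroxymethyl)dihydrofuran-2(3H)-one (trans lactone), via diol acid 16 (not isolated), via cis lactone 17 (not isolated)
Conditions: AcOH/THF/H2O (3:1:1), 40 °C; concentrate; PPTS (0.2 equiv), PhMe, 50 °C
Reagents that add atoms: none
Why: Acetic acid hydrolyses the 1,3-dioxane ketal (acetone leaves) to diol acid 16, either hydroxymethyl arm adds to the protonated carboxyl with loss of water, and lactones 17 and 18 then interconvert because the remaining CH2OH adds to the lactone carbonyl to give a bridged 2,6-dioxabicyclo[2.2.1]heptan-1-ol adduct that can reopen at either ring C–O bond. The closest known reaction type is the thermodynamically controlled, diastereotopic-group-selective lactonisation of acids carrying a 2-substituted 1,3-diol, coupled with translactonisation of 3-hydroxymethyl butyrolactones. The ring closes 5-exo-trig at the carboxyl carbon, forming the O1–C2 bond. The new stereocentre C4 is controlled by C3 under thermodynamic substrate control, because the trans lactone avoids the contact between CH2OH and the bulky CH(OTBS)Ar group on adjacent ring carbons, so the equilibrium should drain to 18. The step needs arm selectivity, secured by that C3 bias, and chemoselectivity for the ketal over the silyl ethers, secured by using only weak acids (AcOH, then PPTS) and a non-polar, non-nucleophilic solvent for the equilibration so that the benzylic C–OSi bond is not ionised, while the hindered secondary TBS ether and the aryl TIPS ether are stable to such acids.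

Step 9
Reactants: 18 (3S,4S)-3-[(S)-(tert-butyldimethylsilyloxy)(3-methoxy-4-triisopropylsilyloxyphenyl)methyl]-4-(hydroxymethyl)dihydrofuran-2(3H)-one
Product: 19 [(3R,4S)-4-[(S)-(tert-butyldimethylsilyloxy)(3-methoxy-4-triisopropylsilyloxyphenyl)methyl]-5-oxotetrahydrofuran-3-yl]methyl trifluoromethanesulfonate
Conditions: Tf2O, 2,6-lutidine, CH2Cl2, −78 → −40 °C; used crude at once
Reagents that add atoms: triflic anhydride, O=S(=O)(OS(=O)(=O)C(F)(F)F)C(F)(F)F
Why: O-sulfonylation of the primary alcohol with triflic anhydride and a hindered, non-nucleophilic base should be clean at low temperature, since lutidine does not remove the C3 proton and attack of the silyloxy oxygen on the triflate would need a strained trans-fused bicyclo[3.3.0] ring system.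

Step 10
Reactants: 19 [(3R,4S)-4-[(S)-(tert-butyldimethylsilyloxy)(3-methoxy-4-triisopropylsilyloxyphenyl)methyl]-5-oxotetrahydrofuran-3-yl]methyl trifluoromethanesulfonate; 20 4-bromo-1,2-dimethoxybenzene
Product: 22 (3S,4R)-3-[(S)-(tert-butyldimethylsilyloxy)(3-methoxy-4-triisopropylsilyloxyphenyl)methyl]-4-(3,4-dimethoxybenzyl)dihydrofuran-2(3H)-one, via arylmagnesium bromide 21 (not isolated)
Conditions: 20, Mg, THF, 40 °C; then 19, CuBr·SMe2 (10 mol%), THF, −78 → −30 °C; NH4Cl (aq)
Reagents that add atoms: none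
Why: Copper-catalysed sp3–sp2 cross-coupling of a primary alkyl triflate with an aryl Grignard reagent should be much faster at −78 °C than addition of the arylmagnesium species to the lactone carbonyl, and substitution at the CH2 carbon leaves C4 untouched.

Step 11
Reactants: 22 (3S,4R)-3-[(S)-(tert-butyldimethylsilyloxy)(3-methoxy-4-triisopropylsilyloxyphenyl)methyl]-4-(3,4-dimethoxybenzyl)dihydrofuran-2(3H)-one
Product: 23 (3S,4R)-4-(3,4-dimethoxybenzyl)-3-[(S)-hydroxy(4-hydroxy-3-methoxyphenyl)methyl]dihydrofuran-2(3H)-one (target)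
Conditions: TBAF, AcOH (1:1), THF, 0 °C → rt
Reagents that add atoms: none
Why: Fluoride-mediated desilylation should cleave both the aryl TIPS and the secondary TBS ether, while the acetic acid buffer keeps phenoxide and alkoxide protonated so that retro-aldol cleavage, β-elimination and quinone methide formation should not compete.

Compound list
1 | 2,2-dimethyl-1,3-dioxan-5-one | CC1(C)OCC(=O)CO1 | starting material
2 | benzyl (triphenylphosphoranylidene)acetate | O=C(OCc1ccccc1)C=P(c1ccccc1)(c1ccccc1)c1ccccc1 | starting material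
3 | benzyl 2-(2,2-dimethyl-1,3-dioxan-5-ylidene)acetate | CC1(C)OCC(=CC(=O)OCc2ccccc2)CO1 | intermediate
4 | 2-(2,2-dimethyl-1,3-dioxan-5-yl)acetic acid | CC1(C)OCC(CC(=O)O)CO1 | intermediate
5 | (S)-4-benzyl-2-oxazolidinone | O=C1N[C@@H](Cc2ccccc2)CO1 | starting material
6 | 2-(2,2-dimethyl-1,3-dioxan-5-yl)acetic pivalic anhydride (not isolated) | CC1(C)OCC(CC(=O)OC(=O)C(C)(C)C)CO1 | intermediate
7 | (S)-4-benzyl-3-[2-(2,2-dimethyl-1,3-dioxan-5-yl)acetyl]oxazolidin-2-one | CC1(C)OCC(CC(=O)N2[C@@H](Cc3ccccc3)COC2=O)CO1 | intermediate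
8 | vanillin | COc1cc(C=O)ccc1O | starting material
9 | 3-methoxy-4-(triisopropylsilyloxy)benzaldehyde | COc1cc(C=O)ccc1O[Si](C(C)C)(C(C)C)C(C)C | intermediate
10 | Z dibutylboron enolate of 7 (not isolated) | CCCCB(CCCC)O/C(=C\C1COC(C)(C)OC1)N1[C@@H](Cc2ccccc2)COC1=O | intermediate
11 | dibutylborinate of aldol 12 (boron aldolate, not isolated) | COc1cc([C@@H](OB(CCCC)CCCC)[C@@H](C(=O)N2[C@@H](Cc3ccccc3)COC2=O)C2COC(C)(C)OC2)ccc1O[Si](C(C)C)(C(C)C)C(C)C | intermediate
12 | (S)-4-benzyl-3-[(2S,3S)-2-(2,2-dimethyl-1,3-dioxan-5-yl)-3-hydroxy-3-(3-methoxy-4-triisopropylsilyloxyphenyl)propanoyl]oxazolidin-2-one | COc1cc([C@@H](O)[C@@H](C(=O)N2[C@@H](Cc3ccccc3)COC2=O)C2COC(C)(C)OC2)ccc1O[Si](C(C)C)(C(C)C)C(C)C | intermediate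
13 | (S)-4-benzyl-3-[(2S,3S)-3-(tert-butyldimethylsilyloxy)-2-(2,2-dimethyl-1,3-dioxan-5-yl)-3-(3-methoxy-4-triisopropylsilyloxyphenyl)propanoyl]oxazolidin-2-one | COc1cc([C@@H](O[Si](C)(C)C(C)(C)C)[C@@H](C(=O)N2[C@@H](Cc3ccccc3)COC2=O)C2COC(C)(C)OC2)ccc1O[Si](C(C)C)(C(C)C)C(C)C | intermediate
14 | (2S,3S)-3-(tert-butyldimethylsilyloxy)-2-(2,2-dimethyl-1,3-dioxan-5-yl)-3-(3-methoxy-4-triisopropylsilyloxyphenyl)propaneperoxoic acid (not isolated) | COc1cc([C@@H](O[Si](C)(C)C(C)(C)C)[C@@H](C(=O)OO)C2COC(C)(C)OC2)ccc1O[Si](C(C)C)(C(C)C)C(C)C | intermediate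
15 | (2S,3S)-3-(tert-butyldimethylsilyloxy)-2-(2,2-dimethyl-1,3-dioxan-5-yl)-3-(3-methoxy-4-triisopropylsilyloxyphenyl)propanoic acid | COc1cc([C@@H](O[Si](C)(C)C(C)(C)C)[C@@H](C(=O)O)C2COC(C)(C)OC2)ccc1O[Si](C(C)C)(C(C)C)C(C)C | intermediate
16 | (2S,3S)-3-(tert-butyldimethylsilyloxy)-2-(1,3-dihydroxypropan-2-yl)-3-(3-methoxy-4-triisopropylsilyloxyphenyl)propanoic acid (not isolated) | COc1cc([C@@H](O[Si](C)(C)C(C)(C)C)[C@@H](C(=O)O)C(CO)CO)ccc1O[Si](C(C)C)(C(C)C)C(C)C | intermediate
17 | (3S,4R)-3-[(S)-(tert-butyldimethylsilyloxy)(3-methoxy-4-triisopropylsilyloxyphenyl)methyl]-4-(hydroxymethyl)dihydrofuran-2(3H)-one (cis lactone, not isolated) | COc1cc([C@@H](O[Si](C)(C)C(C)(C)C)[C@H]2C(=O)OC[C@H]2CO)ccc1O[Si](C(C)C)(C(C)C)C(C)C | intermediate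
18 | (3S,4S)-3-[(S)-(tert-butyldimethylsilyloxy)(3-methoxy-4-triisopropylsilyloxyphenyl)methyl]-4-(hydroxymethyl)dihydrofuran-2(3H)-one (trans lactone) | COc1cc([C@@H](O[Si](C)(C)C(C)(C)C)[C@H]2C(=O)OC[C@@H]2CO)ccc1O[Si](C(C)C)(C(C)C)C(C)C | intermediate
19 | [(3R,4S)-4-[(S)-(tert-butyldimethylsilyloxy)(3-methoxy-4-triisopropylsilyloxyphenyl)methyl]-5-oxotetrahydrofuran-3-yl]methyl trifluoromethanesulfonate | COc1cc([C@@H](O[Si](C)(C)C(C)(C)C)[C@H]2C(=O)OC[C@@H]2COS(=O)(=O)C(F)(F)F)ccc1O[Si](C(C)C)(C(C)C)C(C)C | intermediate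
20 | 4-bromo-1,2-dimethoxybenzene | COc1ccc(Br)cc1OC | starting material
21 | 3,4-dimethoxyphenylmagnesium bromide (not isolated) | COc1ccc([Mg]Br)cc1OC | intermediate
22 | (3S,4R)-3-[(S)-(tert-butyldimethylsilyloxy)(3-methoxy-4-triisopropylsilyloxyphenyl)methyl]-4-(3,4-dimethoxybenzyl)dihydrofuran-2(3H)-one | COc1cc([C@@H](O[Si](C)(C)C(C)(C)C)[C@H]2C(=O)OC[C@@H]2Cc2ccc(OC)c(OC)c2)ccc1O[Si](C(C)C)(C(C)C)C(C)C | intermediate
23 | (3S,4R)-4-(3,4-dimethoxybenzyl)-3-[(S)-hydroxy(4-hydroxy-3-methoxyphenyl)methyl]dihydrofuran-2(3H)-one | COc1cc([C@@H](O)[C@H]2C(=O)OC[C@@H]2Cc2ccc(OC)c(OC)c2)ccc1O | target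

Total step count: 11. Longest linear sequence: 10 steps (1, 2, 3, 5, 6, 7, 8, 9, 10, 11); step 4 is a one-step side branch.

Steps most likely to fail

Step 8. Under acid weak enough to leave the benzylic silyl ether un-ionised, acyl migration between the two lactones may be too slow, so the arm selection could stay near its kinetic level instead of reaching equilibrium. The fallback sets out from the mixture of 18 and 17 and comes back at 18; it corrects the β-centre by enolisation in place of acyl migration. The free hydroxymethyl group of both lactones would be oxidised with Dess–Martin periodinane (NaHCO3, CH2Cl2), giving the cis aldehyde (3S,4S)-4-[(S)-(tert-butyldimethylsilyloxy)(3-methoxy-4-triisopropylsilyloxyphenyl)methyl]-5-oxotetrahydrofuran-3-carbaldehyde (F1) from 17 and the trans aldehyde (3R,4S)-4-[(S)-(tert-butyldimethylsilyloxy)(3-methoxy-4-triisopropylsilyloxyphenyl)methyl]-5-oxotetrahydrofuran-3-carbaldehyde (F2) from 18. The former C4 is then α to an aldehyde, so brief exposure to Et3N in CH2Cl2 should epimerise F1 through its enol to the more stable trans aldehyde F2; ring-opening β-elimination is disfavoured because the ring C–O bond lies near the nodal plane of the enol. NaBH4 in THF/MeOH at −78 °C should then reduce the aldehyde group of F2 in preference to the lactone and return 18.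

Step 10. The arylmagnesium reagent may add to the lactone carbonyl or remove the C3 proton (followed by ring closure onto the CH2OTf carbon), and the triflate may decompose before it couples. The fallback sets out from 18 and comes back at 22; it replaces the basic magnesium nucleophile by a neutral organozinc. Appel-type iodination of 18 (I2, PPh3, imidazole, CH2Cl2) should give (3S,4R)-3-[(S)-(tert-butyldimethylsilyloxy)(3-methoxy-4-triisopropylsilyloxyphenyl)methyl]-4-(iodomethyl)dihydrofuran-2(3H)-one (F3) with both ring stereocentres untouched. Zinc insertion into F3 (Zn dust, LiCl, THF) should convert it into [(3R,4S)-4-[(S)-(tert-butyldimethylsilyloxy)(3-methoxy-4-triisopropylsilyloxyphenyl)methyl]-5-oxotetrahydrofuran-3-yl]methylzinc iodide (F4), which neither adds to nor deprotonates a lactone. Negishi coupling of F4 with 20 (Pd(OAc)2, SPhos, THF, rt to 50 °C) should then deliver 22.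

Step 7. Attack of hydroperoxide at the hindered exocyclic carbonyl (α-branched, β-silyloxy) may be slow, so that opening of the oxazolidinone ring and loss of the aryl silyl ether could compete. The fallback sets out from 12 and comes back at 15; it removes the auxiliary before the bulky silyl group is installed. LiOH/H2O2 cleavage of the free aldol 12 (THF/H2O, 0 °C, then Na2SO3) should give (2S,3S)-2-(2,2-dimethyl-1,3-dioxan-5-yl)-3-hydroxy-3-(3-methoxy-4-triisopropylsilyloxyphenyl)propanoic acid (F5) at the much less hindered acyl carbon. Treatment of F5 with excess TBSOTf and 2,6-lutidine in CH2Cl2 should silylate both the alcohol and the acid to give tert-butyldimethylsilyl (2S,3S)-3-(tert-butyldimethylsilyloxy)-2-(2,2-dimethyl-1,3-dioxan-5-yl)-3-(3-methoxy-4-triisopropylsilyloxyphenyl)propanoate (F6) as the bis-silylated compound. Brief K2CO3 in aqueous MeOH/THF at 0 °C should then hydrolyse only the labile silyl ester of F6 and return 15.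

Further compounds
F1 | step 8 | (3S,4S)-4-[(S)-(tert-butyldimethylsilyloxy)(3-methoxy-4-triisopropylsilyloxyphenyl)methyl]-5-oxotetrahydrofuran-3-carbaldehyde (cis) | COc1cc([C@@H](O[Si](C)(C)C(C)(C)C)[C@H]2C(=O)OC[C@H]2C=O)ccc1O[Si](C(C)C)(C(C)C)C(C)C
F2 | step 8 | (3R,4S)-4-[(S)-(tert-butyldimethylsilyloxy)(3-methoxy-4-triisopropylsilyloxyphenyl)methyl]-5-oxotetrahydrofuran-3-carbaldehyde (trans) | COc1cc([C@@H](O[Si](C)(C)C(C)(C)C)[C@H]2C(=O)OC[C@@H]2C=O)ccc1O[Si](C(C)C)(C(C)C)C(C)C
F3 | step 10 | (3S,4R)-3-[(S)-(tert-butyldimethylsilyloxy)(3-methoxy-4-triisopropylsilyloxyphenyl)methyl]-4-(iodomethyl)dihydrofuran-2(3H)-one | COc1cc([C@@H](O[Si](C)(C)C(C)(C)C)[C@H]2C(=O)OC[C@@H]2CI)ccc1O[Si](C(C)C)(C(C)C)C(C)C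
F4 | step 10 | [(3R,4S)-4-[(S)-(tert-butyldimethylsilyloxy)(3-methoxy-4-triisopropylsilyloxyphenyl)methyl]-5-oxotetrahydrofuran-3-yl]methylzinc iodide | COc1cc([C@@H](O[Si](C)(C)C(C)(C)C)[C@H]2C(=O)OC[C@@H]2C[Zn]I)ccc1O[Si](C(C)C)(C(C)C)C(C)C
F5 | step 7 | (2S,3S)-2-(2,2-dimethyl-1,3-dioxan-5-yl)-3-hydroxy-3-(3-methoxy-4-triisopropylsilyloxyphenyl)propanoic acid | COc1cc([C@@H](O)[C@@H](C(=O)O)C2COC(C)(C)OC2)ccc1O[Si](C(C)C)(C(C)C)C(C)C
F6 | step 7 | tert-butyldimethylsilyl (2S,3S)-3-(tert-butyldimethylsilyloxy)-2-(2,2-dimethyl-1,3-dioxan-5-yl)-3-(3-methoxy-4-triisopropylsilyloxyphenyl)propanoate | COc1cc([C@@H](O[Si](C)(C)C(C)(C)C)[C@@H](C(=O)O[Si](C)(C)C(C)(C)C)C2COC(C)(C)OC2)ccc1O[Si](C(C)C)(C(C)C)C(C)C
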